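**Retrosynthetic overview**
- Aryl ether last: target ⇒ cis hydroxymethyl acetate + umbelliferone (Mitsunobu at the primary CH2OH).
- Key C–C bond = ring bond between the CH(CH2O) carbon and the C(=CH2) carbon. The terminal epoxide of an acyclic epoxy-alkyne is opened by Cp2TiCl, so its carbon reacts as a nucleophilic β-titanoxy radical (reversed polarity of an epoxide) and adds 6-exo-dig to the alkyne. This one step makes the ring, the CH2OH, the exocyclic methylene and the second stereocentre.
- Epoxy-alkyne ⇒ ene-yne acetate ⇒ (R)-homoallylic alcohol (epoxidation, acetylation).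
- (R)-Alcohol ⇒ pent-4-ynal + prenyl unit by Brown asymmetric reverse prenylation (sets the carbinol centre and the CMe2 group); aldehyde from pent-4-yn-1-ol.
- Ring order: the carbocycle is the only ring built (step 5); the coumarin bicycle is bought as umbelliferone.

Assumption: the SMILES is read as the cis isomer with the acetoxy carbon R and the CH–CH2OAr carbon S; pent-4-yn-1-ol, prenylmagnesium chloride solution, (−)-Ipc2BOMe and umbelliferone are taken as commercial.

**Step 1**
Reactants: 1 pent-4-yn-1-ol
Product: 2 pent-4-ynal
Conditions: TEMPO (10 mol %), PhI(OAc)2 (1.1 equiv), CH2Cl2, rt; aqueous NaHCO3/Na2S2O3 wash, used as a dried solution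
Reagents that add atoms: none
Why: TEMPO/PhI(OAc)2 (Piancatelli–Margarita) oxidation stops at the aldehyde and leaves the terminal alkyne untouched; no stereocentre is formed.

**Step 2**
Reactants: 2 pent-4-ynal; 3 prenylmagnesium chloride; 4 (−)-B-methoxydiisopinocampheylborane
Product: 7 (4R)-3,3-dimethyloct-1-en-7-yn-4-ol, via prenyldiisopinocampheylborane 5 (not isolated), via borinate ester 6 (not isolated)
Conditions: 3 + 4, Et2O/THF, −78 to 0 °C; then 2, −78 °C, 3 h; then NaOH, H2O2, 0 °C to rt
Reagents that add atoms: none
Why: Brown asymmetric allylboration (reverse prenylation): borane 5, with boron on the CH2 terminus, adds through a closed chair transition state at its γ-carbon to create the CMe2 centre, and the (+)-α-pinene-derived Ipc groups direct attack to the Si face of the aldehyde, which sets the carbinol as R (about 90–95% ee expected; the antipodal borane would give the S alcohol).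

**Step 3**
Reactants: 7 (4R)-3,3-dimethyloct-1-en-7-yn-4-ol
Product: 8 (4R)-3,3-dimethyloct-1-en-7-yn-4-yl acetate
Conditions: Ac2O, DMAP (cat.), pyridine, rt to 40 °C
Reagents that add atoms: acetic anhydride, CC(=O)OC(C)=O
Why: DMAP-catalysed acylation of the hindered secondary alcohol installs the acetate of the target early and prevents cyclic ether formation from the later epoxide; the stereocentre is not touched.

**Step 4**
Reactants: 8 (4R)-3,3-dimethyloct-1-en-7-yn-4-yl acetate
Product: 9 (3R)-2-methyl-2-(oxiran-2-yl)hept-6-yn-3-yl acetate (about 1:1 mixture of epimers at the oxirane carbon)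
Conditions: mCPBA (2.5 equiv), CH2Cl2, 0 °C to rt, 36 h
Reagents that add atoms: mCPBA (3-chloroperoxybenzoic acid), O=C(OO)c1cccc(Cl)c1
Why: Prilezhaev epoxidation attacks the alkene much faster than the terminal alkyne; the epimer mixture at the new oxirane carbon does not matter because this carbon becomes a planar radical in step 5.

**Step 5**
Reactants: 9 (3R)-2-methyl-2-(oxiran-2-yl)hept-6-yn-3-yl acetate
Product: 10 (1R,3S)-3-(hydroxymethyl)-2,2-dimethyl-4-methylidenecyclohexyl acetate
Conditions: Cp2TiCl2 (20 mol %), Mn dust (2 equiv), 2,4,6-collidine·HCl (2.5 equiv), THF (0.01 M), rt, 9 added over 6 h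
Reagents that add atoms: none
Why: Nugent–RajanBabu/Gansäuer reductive epoxide opening: Cp2TiCl (trivalent titanium, regenerated by Mn) turns the substituted oxirane carbon, an electrophile in polar chemistry, into a nucleophilic β-titanoxy carbon radical that closes the ring by 6-exo-dig addition to the alkyne; the vinyl radical takes H from THF to give the exocyclic methylene, collidinium chloride protonates the O–Ti bond, and the new stereocentre is set cis to the acetate (S) in a chair-like Beckwith–Houk transition state with CH2O[Ti] and OAc both pseudo-equatorial (both epoxide epimers converge; cis:trans of about 4:1 or better expected, minor isomer removed by chromatography).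

**Step 6**
Reactants: 10 (1R,3S)-3-(hydroxymethyl)-2,2-dimethyl-4-methylidenecyclohexyl acetate; 11 umbelliferone (7-hydroxycoumarin)
Product: 12 (1R,3S)-2,2-dimethyl-4-methylidene-3-{[(2-oxo-2H-chromen-7-yl)oxy]methyl}cyclohexyl acetate (target)
Conditions: PPh3 (1.5 equiv), DIAD (1.5 equiv), THF, 0 °C to rt
Reagents that add atoms: none
Why: Mitsunobu etherification: the primary alcohol is activated as its alkoxyphosphonium salt and displaced by the acidic phenol (pKa about 7.8) in an SN2 step at CH2, so neither stereocentre nor the acetate is touched.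

**Compound list**
1 | pent-4-yn-1-ol | C#CCCCO | starting material
2 | pent-4-ynal | C#CCCC=O | intermediate
3 | prenylmagnesium chloride (3-methylbut-2-en-1-ylmagnesium chloride) | CC(C)=CC[Mg]Cl | starting material
4 | (−)-B-methoxydiisopinocampheylborane, (−)-Ipc2BOMe, from (+)-α-pinene | COB([C@@H]1C[C@@H]2C[C@H]([C@H]1C)C2(C)C)[C@@H]1C[C@@H]2C[C@H]([C@H]1C)C2(C)C | starting material
5 | B-(3-methylbut-2-en-1-yl)diisopinocampheylborane (not isolated) | CC(C)=CCB([C@@H]1C[C@@H]2C[C@H]([C@H]1C)C2(C)C)[C@@H]1C[C@@H]2C[C@H]([C@H]1C)C2(C)C | intermediate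
6 | (4R)-3,3-dimethyloct-1-en-7-yn-4-yl diisopinocampheylborinate (not isolated) | C#CCC[C@@H](OB([C@@H]1C[C@@H]2C[C@H]([C@H]1C)C2(C)C)[C@@H]1C[C@@H]2C[C@H]([C@H]1C)C2(C)C)C(C)(C)C=C | intermediate
7 | (4R)-3,3-dimethyloct-1-en-7-yn-4-ol | C#CCC[C@@H](O)C(C)(C)C=C | intermediate
8 | (4R)-3,3-dimethyloct-1-en-7-yn-4-yl acetate | C#CCC[C@@H](OC(C)=O)C(C)(C)C=C | intermediate
9 | (3R)-2-methyl-2-(oxiran-2-yl)hept-6-yn-3-yl acetate, both epimers at the oxirane carbon | C#CCC[C@@H](OC(C)=O)C(C)(C)C1CO1 | intermediate
10 | (1R,3S)-3-(hydroxymethyl)-2,2-dimethyl-4-methylidenecyclohexyl acetate (cis) | C=C1CC[C@@H](OC(C)=O)C(C)(C)[C@H]1CO | intermediate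
11 | umbelliferone (7-hydroxy-2H-chromen-2-one) | Oc1ccc2ccc(=O)oc2c1 | starting material
12 | (1R,3S)-2,2-dimethyl-4-methylidene-3-{[(2-oxo-2H-chromen-7-yl)oxy]methyl}cyclohexyl acetate | C=C1CC[C@@H](OC(C)=O)C(C)(C)[C@H]1COc1ccc2ccc(=O)oc2c1 | target

**Totals**
Total step count: 6. Longest linear sequence: 6 steps (1 → 2 → 7 → 8 → 9 → 10 → 12).

**Steps most likely to fail, with fallbacks**

Step 5 (radical ring closure). The 6-exo-dig addition of a hindered secondary radical to an unactivated alkyne is slower than the well-known 5-exo cases. It may lose to 1,5-hydrogen transfer from the propargylic CH2 or to reductive deoxygenation of the epoxide, and the cis:trans ratio may be modest. The fallback leaves out the epoxide and closes the ring by a Pd-catalysed borylative enyne cyclisation. It sets out from acetate 8: Pd(OAc)2 (5 mol %), B2pin2, MeOH, toluene, 50 °C. Markovnikov hydropalladation of the alkyne, 6-exo carbopalladation of the vinyl group and boron transfer give 2-{[(1S,3R)-3-acetoxy-2,2-dimethyl-6-methylidenecyclohexyl]methyl}-4,4,5,5-tetramethyl-1,3,2-dioxaborolane F1 (diastereomer ratio to be determined, cis isomer separated). NaBO3·4H2O in THF/H2O then oxidises the C–B bond to C–OH, and the route is rejoined at alcohol 10.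

Step 6 (Mitsunobu). The carbinol is primary but β-branched and next to a quaternary centre, so the SN2 step may be slow and elimination to the diene may compete. The fallback is a two-stage alkylation through a discrete sulfonate. It sets out from alcohol 10: Tf2O and 2,6-lutidine in CH2Cl2 at −78 °C give [(1S,3R)-3-acetoxy-2,2-dimethyl-6-methylidenecyclohexyl]methyl trifluoromethanesulfonate F2. This is displaced at 0 °C in DMF by the caesium salt of umbelliferone 11 (Cs2CO3), which arrives at target 12.

Step 4 (epoxidation). The alkene is monosubstituted and neopentylic, so the epoxidation is slow and must not touch the alkyne. The fallback builds the oxirane from a carbonyl group instead. It sets out from acetate 8: ozonolysis (O3, CH2Cl2, −78 °C, then Me2S; the alkene reacts far faster than the alkyne) gives (3R)-2,2-dimethyl-1-oxohept-6-yn-3-yl acetate F3. Corey–Chaykovsky methylenation with dimethylsulfonium methylide (Me3SI, KN(SiMe3)2, THF, −10 °C) then returns epoxide 9 as the same inconsequential epimer mixture.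

**Further compounds**
F1 | step 5 | 2-{[(1S,3R)-3-acetoxy-2,2-dimethyl-6-methylidenecyclohexyl]methyl}-4,4,5,5-tetramethyl-1,3,2-dioxaborolane | C=C1CC[C@@H](OC(C)=O)C(C)(C)[C@H]1CB1OC(C)(C)C(C)(C)O1
F2 | step 6 | [(1S,3R)-3-acetoxy-2,2-dimethyl-6-methylidenecyclohexyl]methyl trifluoromethanesulfonate | C=C1CC[C@@H](OC(C)=O)C(C)(C)[C@H]1COS(=O)(=O)C(F)(F)F
F3 | step 4 | (3R)-2,2-dimethyl-1-oxohept-6-yn-3-yl acetate | C#CCC[C@@H](OC(C)=O)C(C)(C)C=O
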